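Begin with the easy step: one molecule of starting material takes one molecule of partner and gives target. If that were the whole flask, the 0.572 M of partner would cover the 0.52 M of starting material, and we should expect none of it left.

common to all: second substrate 1.04 M; partner 0.572 M
- gamma: starting material 0.35 M (in portions, 2); free catalyst 0.52 mM; run made earlier; portions every 20 h
- theta: starting material 0.78 M (in portions, 2); free catalyst 0.52 mM; run made earlier; portions every 20 h
- beta: starting material 0.52 M (in portions, 2); free catalyst 0.78 mM; run made earlier; portions every 20 h
- flask: starting material 0.52 M (in portions, 2); free catalyst 0.52 mM; the portions of starting material follow each other after 20 h, the first at the start; time 30 d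

| run | time / d | starting material / % | uncatalysed product / % | target / % | catalyst intermediate A / % |
|---|---|---|---|---|---|
| gamma | 6.00 | 44.4 | 32.8 | 23.7 | 0 |
| gamma | 12.0 | 44.0 | 32.7 | 23.9 | 0.5 |
| gamma | 20.0 | 44.5 | 32.8 | 21.8 | 0 |
| gamma | 25.0 | 44.6 | 33.1 | 23.1 | 1.9 |
| gamma | 30.0 | 43.3 | 30.9 | 23.9 | 0 |
| theta | 2.50 | 63.3 | 23.2 | 13.6 | 0.1 |
| theta | 8.00 | 61.6 | 23.2 | 14.4 | 0 |
| theta | 15.0 | 59.2 | 25.6 | 16.9 | 0.8 |
| theta | 20.0 | 59.2 | 23.5 | 15.3 | 0.4 |
| theta | 30.0 | 58.6 | 25.2 | 16.2 | 0 |
| beta | 2.50 | 60.5 | 19.3 | 20.3 | 0.9 |
| beta | 5.00 | 56.8 | 22.5 | 20.9 | 0 |
| beta | 8.00 | 58.0 | 20.6 | 21.0 | 1.2 |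
| beta | 15.0 | 57.2 | 20.4 | 19.7 | 0.7 |
| beta | 30.0 | 58.0 | 22.9 | 21.6 | 0 |

(standard deviation of a reading: 1 percentage point)

- the analysis behind the earlier runs scatters by 1 percentage point, standard deviation

* the species in which most of what was charged as starting material, at 30 d sits (uncatalysed product / target / catalyst intermediate A / starting material)
* the largest share itself, whichever of these holds it, in percent of the starting material charged

Now add the uncatalysed product, which we take to use one partner too. The split between the products moves, but the partner needed does not, so our figure stays at none.

The runs disagree. Averaging its last two readings, gamma used 0.196 M of starting material, less than its 0.572 M of partner, and yet it stands still. So we add the rest: we suppose that partner is the limiting reagent and that it has a further fork, into something no column shows, probably by way of the second substrate. We follow one molecule of partner and ask its chance of ending on starting material, reading theta the same way and placing the flask between the two runs in step with its charge: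

gamma: 0.343

theta: 0.560

flask: 0.429

This is the catch, the share of the partner charged that ends on starting material. Multiplied by [partner] as charged and divided by [starting material] as charged, it gives the part of the starting material used, so the last fork lifts our figure from none to:

starting material left: 52.8%

The forecast says starting material at 52.5%, noting “Reaction stops with starting material still present”. Our own figure is 52.8%. Both draw on gamma and theta, so their nearness is no check.

The flask gives starting material at 51.2%, with uncatalysed product at 29.6% and target at 19.3%.

    starting material + free catalyst ⇌ catalyst intermediate A (K = 1.40 M⁻¹, k = 0.0730 M⁻¹ s⁻¹)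
    partner + catalyst intermediate A → free catalyst + target (k = 0.0470 M⁻¹ s⁻¹)
    second substrate + free catalyst ⇌ catalyst intermediate B (K = 30.0 M⁻¹, k = 0.0140 M⁻¹ s⁻¹)
    partner + catalyst intermediate B → free catalyst + second product (k = 0.0140 M⁻¹ s⁻¹)
    starting material + partner → uncatalysed product (k = 9.20 × 10⁻⁶ M⁻¹ s⁻¹)

The result puts the catch of the flask at 0.444, against our 0.429, and 0.318 M of second product stands beside it. A neighbouring flask with 0.0013 M of free catalyst keeps 65.9% of its starting material, a catch of 0.310, lower than in our flask. Our flask has come to rest: partner is at 0% of its charge by 30.0 d. Starting material reads 51.2% at 15.0 d and 51.2% at 30.0 d, and at 300 d it still reads 51.2%.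

(All runs come from a simulation from invented constants; scatter was added.)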